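Retrosynthetic overview
1. The last operation is a global hydrogenolysis (14 O-benzyl groups, 3 C–Br bonds) of a protected dimer. The dimer comes from a Lewis-acid Friedel–Crafts union, C4 (upper unit) to C6 (lower unit), of a 4β-alkoxy-6,8-dibromo electrophile with an 8-bromo nucleophile. Both partners are made from one monomer, tetra-O-benzylepicatechin, and tri-O-benzylgallic acid.
2. The monomer comes from racemic tetra-O-benzylflavan-3-one. C2 and C3 are set together (cis, 2R,3R) by asymmetric hydrogenation with dynamic kinetic resolution, because C2 of the ketone is labile.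
3. Ring C (O1–C2–C3–C4–C4a–C8a) is not closed as a six-membered ring. An acyclic α-diazoketone (C4 is the diazo carbon) adds to ring A (Buchner reaction) and gives a five-membered furanone ring O1–C2–C3–C4–C8a fused to the cyclopropane C4–C4a–C8a. Acid then moves C4 from C8a to C4a, a 5 → 6 ring expansion with rearomatisation.
4. The enabling feature is that ring A is a phloroglucinol ether. Its C8a=C4a bond carries O1 and is activated by the oxygens on C5 and C7, so it accepts the carbenoid. O1 stabilises the charge at C8a, which singles out the C4–C8a bond for cleavage. The two ortho carbons of the 3,5-dibenzyloxyphenoxy group are equivalent.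
5. Ring order: the arenes are bought, then cyclopropane and furanone form (both transient), then the pyranone ring C. The same sequence serves both flavan units. The diazoketone is assembled from an aldehyde, CHCl3, a phenol and CH2N2.

Key step: step 4

Remark (numbering): flavan numbering is O1, C2, C3, C4, C4a, C5–C8, C8a, with rings A (benzo), B (2-aryl) and C (pyran); α is the face that carries the 2-aryl group and β the opposite face.
Assumption: 3,4-bis(benzyloxy)benzaldehyde, 3,5-bis(benzyloxy)phenol and 3,4,5-tris(benzyloxy)benzoic acid are taken as commercial.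
Assumption: which antipode of the Ru catalyst of step 5 leads to the (2R,3R) alcohol cannot be derived safely from the models for 2-substituted cycloalkanones, so it is to be fixed in a trial run against a sample made by benzylation of natural (−)-epicatechin.

Step 1
Reactants: 1 3,4-bis(benzyloxy)benzaldehyde
Product: 2 (±)-1-[3,4-bis(benzyloxy)phenyl]-2,2,2-trichloroethanol
Conditions: CHCl3 (3 equiv), DBU (1 equiv), THF, 0 °C → rt
Reagents that add atoms: chloroform, ClC(Cl)Cl
Why: Base-mediated addition of the trichloromethyl anion to an aromatic aldehyde (first stage of the Jocic–Reeve sequence) is general, and the new carbinol centre is racemic, which does not matter because C2 is fixed only in step 5.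

Step 2
Reactants: 2 (±)-1-[3,4-bis(benzyloxy)phenyl]-2,2,2-trichloroethanol; 3 3,5-bis(benzyloxy)phenol
Product: 6 (±)-2-[3,4-bis(benzyloxy)phenyl]-2-[3,5-bis(benzyloxy)phenoxy]acetic acid, via (±)-3-[3,4-bis(benzyloxy)phenyl]-2,2-dichlorooxirane 4 (not isolated), via (±)-2-[3,4-bis(benzyloxy)phenyl]-2-[3,5-bis(benzyloxy)phenoxy]acetyl chloride 5 (not isolated)
Conditions: 3 (1.2 equiv), NaOH (6 equiv), DME–H2O, 0 °C → rt; then 1 M HCl
Reagents that add atoms: sodium hydroxide, [Na+].[OH-] (second carboxyl oxygen)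
Why: In this Jocic–Reeve reaction the alkoxide of 2 closes to the gem-dichlorooxirane 4, the phenoxide of 3 opens it at the benzylic carbon (O1–C2 bond), and the resulting acyl chloride 5 is hydrolysed in the same basic medium, to which benzyl ethers are inert; the product is racemic.

Step 3
Reactants: 6 (±)-2-[3,4-bis(benzyloxy)phenyl]-2-[3,5-bis(benzyloxy)phenoxy]acetic acid
Product: 8 (±)-1-diazo-3-[3,4-bis(benzyloxy)phenyl]-3-[3,5-bis(benzyloxy)phenoxy]propan-2-one, via mixed isobutyl carbonic anhydride of 6 7 (not isolated)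
Conditions: i-BuOCOCl, N-methylmorpholine, THF, −20 °C; then CH2N2 (Et2O), −20 → 0 °C
Reagents that add atoms: diazomethane, C=[N+]=[N-]; isobutyl chloroformate, CC(C)COC(=O)Cl (its atoms remain only in 7)
Why: Acylation of diazomethane by a mixed carbonic anhydride (first stage of the Arndt–Eistert sequence) gives the terminal α-diazoketone under cold, nearly neutral conditions that spare the benzyl ethers, and the stereocentre stays racemic.

Step 4
Reactants: 8 (±)-1-diazo-3-[3,4-bis(benzyloxy)phenyl]-3-[3,5-bis(benzyloxy)phenoxy]propan-2-one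
Product: 11 (±)-5,7-bis(benzyloxy)-2-[3,4-bis(benzyloxy)phenyl]chroman-3-one (tetra-O-benzylflavan-3-one), via norcaradiene (furan-3-one ring O1–C2–C3–C4–C8a fused to cyclopropane C4–C4a–C8a and to a 5,7-bis(benzyloxy)cyclohexadiene) 9 (not isolated), via 5,7-bis(benzyloxy)-2-[3,4-bis(benzyloxy)phenyl]-2H-cyclohepta[b]furan-3(3aH)-one 10 (not isolated)
Conditions: Rh2(OAc)4 (1 mol %), CH2Cl2, 40 °C, slow addition at high dilution; then TFA (0.5 equiv), 0 °C, same flask
Reagents that add atoms: none
Why: Rh2(OAc)4 expels N2 from 8 and the electrophilic carbenoid carbon C4 adds across the C8a=C4a bond of the phenoxy ring (intramolecular Buchner reaction), which closes in one event the cyclopropane C4–C4a–C8a ([2+1] addition) and, through the tether O1–C2–C3, the five-membered furanone ring O1–C2–C3–C4–C8a of norcaradiene 9, in electrocyclic equilibrium with cycloheptatriene 10. TFA then protonates the ketone of 9, the cyclopropane bond C4–C8a breaks heterolytically (the charge at C8a is held by O1 and, through the ring, by the 5- and 7-benzyloxy groups, and the electrons are taken up as the C3=C4 enol), loss of H-4a restores the benzene ring and the enol ketonises, so that C4a now stands between C4 and C8a and the five-membered ring has become the six-membered ring O1–C2–C3–C4–C4a–C8a. The closest known reactions are the Rh-catalysed conversion of 1-diazo-4-arylbutan-2-ones into azulenones with acid-induced rearrangement to 2-tetralones, and the same sequence from 1-diazo-3-aryloxypropan-2-ones to chroman-3-ones. The centres C4, C4a and C8a of 9 and 10 are transient and vanish on aromatisation, and C2 is carried through as a racemic, base-labile centre that step 5 exploits, so no control element is needed here. Site selectivity (ring A against ring B, the benzyl ethers and C2–H) is needed and should follow from ring A being the most electron-rich arene (three oxygen substituents) and being reached by a five-membered closure, whereas addition to the ipso–ortho bond of ring B would need a four-membered one; regioselectivity is no issue because the two ortho carbons of the phenoxy ring are equivalent, and of the two cyclopropane bonds at C4 only C4–C8a can break with the help of O1 and lead back to an arene. Slow addition at high dilution should suppress carbene dimerisation.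

Step 5
Reactants: 11 (±)-tetra-O-benzylflavan-3-one
Product: 12 (2R,3R)-5,7,3',4'-tetra-O-benzylepicatechin
Conditions: RuCl2[(S)-xylbinap][(S)-daipen] or its mirror image (0.5 mol %, see assumption), KOt-Bu (5 mol %), H2 (10 atm), i-PrOH–THF, 25 °C
Reagents that add atoms: none
Why: This is a Ru(diphosphine)(diamine)-catalysed asymmetric hydrogenation under dynamic kinetic resolution, the reaction type established for racemic 2-aryl- and 2-alkoxycycloalkanones: KOt-Bu racemises C2 through the enolate, the chiral catalyst reduces the (2R)-ketone preferentially and delivers hydride to the C3 face anti to the 2-aryl group, which sets C2 (R) and C3 (R) in the cis relation, and benzyl ethers are not touched by this catalyst.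

Step 6
Reactants: 12 (2R,3R)-5,7,3',4'-tetra-O-benzylepicatechin; 13 3,4,5-tris(benzyloxy)benzoic acid
Product: 14 (2R,3R)-5,7,3',4'-tetra-O-benzylepicatechin 3-O-(3,4,5-tri-O-benzylgallate)
Conditions: DCC, DMAP (cat.), CH2Cl2, 0 °C → rt
Reagents that add atoms: none
Why: Steglich esterification acylates the axial 3-OH at oxygen, so C3 keeps its configuration.

Step 7
Reactants: 14 protected epicatechin gallate
Product: 15 8-bromo-5,7,3',4'-tetra-O-benzylepicatechin 3-O-(3,4,5-tri-O-benzylgallate)
Conditions: NBS (1.0 equiv), CH2Cl2, −78 → 0 °C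
Reagents that add atoms: N-bromosuccinimide, O=C1CCC(=O)N1Br
Why: Electrophilic aromatic bromination goes to ring A, the most electron-rich ring, and there to C8, which is less crowded than C6 (flanked by two benzyloxy groups), so C6 is left as the only free nucleophilic position.

Step 8
Reactants: 12 (2R,3R)-5,7,3',4'-tetra-O-benzylepicatechin
Product: 16 4β-(2-ethoxyethoxy)-5,7,3',4'-tetra-O-benzylepicatechin (2,3-cis-3,4-trans)
Conditions: DDQ (2 equiv), 2-ethoxyethanol (5 equiv), CH2Cl2, rt
Reagents that add atoms: 2-ethoxyethanol, CCOCCO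
Why: In this oxidative benzylic C–H alkoxylation DDQ abstracts hydride from C4, which is benzylic to the trioxygenated ring A, and the alcohol adds to the cation from the β face, anti to the axial 3α-oxygen; this centre is ionised again in step 11.

Step 9
Reactants: 16 4β-(2-ethoxyethoxy)-tetra-O-benzylepicatechin; 13 3,4,5-tris(benzyloxy)benzoic acid
Product: 17 4β-(2-ethoxyethoxy)-5,7,3',4'-tetra-O-benzylepicatechin 3-O-(3,4,5-tri-O-benzylgallate)
Conditions: DCC, DMAP (cat.), CH2Cl2, 0 °C → rt
Reagents that add atoms: none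
Why: Steglich esterification at oxygen under non-acidic conditions leaves the benzylic 4-alkoxy group and all stereocentres untouched.

Step 10
Reactants: 17 4β-(2-ethoxyethoxy) gallate
Product: 18 6,8-dibromo-4β-(2-ethoxyethoxy)-5,7,3',4'-tetra-O-benzylepicatechin 3-O-(3,4,5-tri-O-benzylgallate)
Conditions: NBS (2.1 equiv), CH2Cl2, −78 → 0 °C
Reagents that add atoms: N-bromosuccinimide, O=C1CCC(=O)N1Br
Why: Twofold electrophilic aromatic bromination caps both free positions of ring A, so the electrophile (and later the upper unit of the dimer) can no longer act as a Friedel–Crafts nucleophile and self-condensation is excluded.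

Step 11
Reactants: 15 8-bromo nucleophile (2 equiv); 18 6,8-dibromo-4β-alkoxy electrophile
Product: 20 protected dimer: 6,8-dibromo-tetra-O-benzylepicatechin 3-O-(tri-O-benzylgallate)-(4β→6)-8-bromo-tetra-O-benzylepicatechin 3-O-(tri-O-benzylgallate), via C4 benzylic carbocation of the upper unit 19 (not isolated)
Conditions: TMSOTf (20 mol %), 4 Å MS, CH2Cl2, −78 → −30 °C; Et3N quench
Reagents that add atoms: none
Why: In this Lewis-acid-promoted Friedel–Crafts alkylation (the halo-capping variant of the flavan-4-yl cation coupling) ionisation of the 4-alkoxy group gives cation 19, the only free electron-rich aromatic C–H in the flask is C6 of 15, which fixes the 4→6 connectivity, and attack from the β face, anti to the axial 3α-galloyloxy group, sets C4 in the 3,4-trans relation.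

Step 12
Reactants: 20 protected tribromo dimer
Product: 21 procyanidin B-5 3,3'-di-O-gallate
Conditions: H2 (1 atm), 20 % Pd(OH)2/C, Et3N (3.3 equiv), THF–MeOH–H2O, rt; filtration, Sephadex LH-20
Reagents that add atoms: none
Why: Catalytic hydrogenolysis removes the fourteen benzyl ethers and hydrodehalogenation removes the three aryl bromides in one operation, the amine buffers the HBr that would otherwise cleave the interflavan bond, and the esters and all five stereocentres are not affected.

Compound list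
1 | 3,4-bis(benzyloxy)benzaldehyde | O=Cc1ccc(OCc2ccccc2)c(OCc2ccccc2)c1 | starting material
2 | (±)-1-[3,4-bis(benzyloxy)phenyl]-2,2,2-trichloroethanol | OC(c1ccc(OCc2ccccc2)c(OCc2ccccc2)c1)C(Cl)(Cl)Cl | intermediate
3 | 3,5-bis(benzyloxy)phenol | Oc1cc(OCc2ccccc2)cc(OCc2ccccc2)c1 | starting material
4 | (±)-3-[3,4-bis(benzyloxy)phenyl]-2,2-dichlorooxirane | ClC1(Cl)OC1c1ccc(OCc2ccccc2)c(OCc2ccccc2)c1 | intermediate
5 | (±)-2-[3,4-bis(benzyloxy)phenyl]-2-[3,5-bis(benzyloxy)phenoxy]acetyl chloride | O=C(Cl)C(Oc1cc(OCc2ccccc2)cc(OCc2ccccc2)c1)c1ccc(OCc2ccccc2)c(OCc2ccccc2)c1 | intermediate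
6 | (±)-2-[3,4-bis(benzyloxy)phenyl]-2-[3,5-bis(benzyloxy)phenoxy]acetic acid | OC(=O)C(Oc1cc(OCc2ccccc2)cc(OCc2ccccc2)c1)c1ccc(OCc2ccccc2)c(OCc2ccccc2)c1 | intermediate
7 | mixed isobutyl carbonic anhydride of 6 (racemic) | CC(C)COC(=O)OC(=O)C(Oc1cc(OCc2ccccc2)cc(OCc2ccccc2)c1)c1ccc(OCc2ccccc2)c(OCc2ccccc2)c1 | intermediate
8 | (±)-1-diazo-3-[3,4-bis(benzyloxy)phenyl]-3-[3,5-bis(benzyloxy)phenoxy]propan-2-one | [N-]=[N+]=CC(=O)C(Oc1cc(OCc2ccccc2)cc(OCc2ccccc2)c1)c1ccc(OCc2ccccc2)c(OCc2ccccc2)c1 | intermediate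
9 | norcaradiene (furan-3-one ring O1–C2–C3–C4–C8a, cyclopropane C4–C4a–C8a; racemic, mixture of C2 epimers) | O=C1C(c2ccc(OCc3ccccc3)c(OCc3ccccc3)c2)OC23C=C(OCc4ccccc4)C=C(OCc4ccccc4)C2C13 | intermediate
10 | 5,7-bis(benzyloxy)-2-[3,4-bis(benzyloxy)phenyl]-2H-cyclohepta[b]furan-3(3aH)-one (racemic, mixture of C2 epimers) | O=C1C(c2ccc(OCc3ccccc3)c(OCc3ccccc3)c2)OC2=CC(OCc3ccccc3)=CC(OCc3ccccc3)=CC12 | intermediate
11 | (±)-5,7-bis(benzyloxy)-2-[3,4-bis(benzyloxy)phenyl]chroman-3-one | O=C1Cc2c(OCc3ccccc3)cc(OCc3ccccc3)cc2OC1c1ccc(OCc2ccccc2)c(OCc2ccccc2)c1 | intermediate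
12 | (2R,3R)-5,7,3',4'-tetra-O-benzylepicatechin | O[C@@H]1Cc2c(OCc3ccccc3)cc(OCc3ccccc3)cc2O[C@@H]1c1ccc(OCc2ccccc2)c(OCc2ccccc2)c1 | intermediate
13 | 3,4,5-tris(benzyloxy)benzoic acid | OC(=O)c1cc(OCc2ccccc2)c(OCc2ccccc2)c(OCc2ccccc2)c1 | starting material
14 | (2R,3R)-5,7,3',4'-tetra-O-benzylepicatechin 3-O-(3,4,5-tri-O-benzylgallate) | O=C(O[C@@H]1Cc2c(OCc3ccccc3)cc(OCc3ccccc3)cc2O[C@@H]1c1ccc(OCc2ccccc2)c(OCc2ccccc2)c1)c1cc(OCc2ccccc2)c(OCc2ccccc2)c(OCc2ccccc2)c1 | intermediate
15 | 8-bromo derivative of 14 | O=C(O[C@@H]1Cc2c(OCc3ccccc3)cc(OCc3ccccc3)c(Br)c2O[C@@H]1c1ccc(OCc2ccccc2)c(OCc2ccccc2)c1)c1cc(OCc2ccccc2)c(OCc2ccccc2)c(OCc2ccccc2)c1 | intermediate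
16 | 4β-(2-ethoxyethoxy)-5,7,3',4'-tetra-O-benzylepicatechin | O[C@@H]1[C@@H](OCCOCC)c2c(OCc3ccccc3)cc(OCc3ccccc3)cc2O[C@@H]1c1ccc(OCc2ccccc2)c(OCc2ccccc2)c1 | intermediate
17 | 3-O-(3,4,5-tri-O-benzylgalloyl) derivative of 16 | O=C(O[C@@H]1[C@@H](OCCOCC)c2c(OCc3ccccc3)cc(OCc3ccccc3)cc2O[C@@H]1c1ccc(OCc2ccccc2)c(OCc2ccccc2)c1)c1cc(OCc2ccccc2)c(OCc2ccccc2)c(OCc2ccccc2)c1 | intermediate
18 | 6,8-dibromo derivative of 17 | O=C(O[C@@H]1[C@@H](OCCOCC)c2c(OCc3ccccc3)c(Br)c(OCc3ccccc3)c(Br)c2O[C@@H]1c1ccc(OCc2ccccc2)c(OCc2ccccc2)c1)c1cc(OCc2ccccc2)c(OCc2ccccc2)c(OCc2ccccc2)c1 | intermediate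
19 | C4 benzylic carbocation derived from 18 | O=C(O[C@@H]1[CH+]c2c(OCc3ccccc3)c(Br)c(OCc3ccccc3)c(Br)c2O[C@@H]1c1ccc(OCc2ccccc2)c(OCc2ccccc2)c1)c1cc(OCc2ccccc2)c(OCc2ccccc2)c(OCc2ccccc2)c1 | intermediate
20 | protected (4β→6) dimer, 6,8-dibromo (upper unit), 8-bromo (lower unit), tetradeca-O-benzyl | O=C(O[C@@H]1[C@@H](c2c(OCc4ccccc4)c(Br)c3c(c2OCc4ccccc4)C[C@@H](OC(=O)c4cc(OCc5ccccc5)c(OCc5ccccc5)c(OCc5ccccc5)c4)[C@@H](c4ccc(OCc5ccccc5)c(OCc5ccccc5)c4)O3)c2c(OCc3ccccc3)c(Br)c(OCc3ccccc3)c(Br)c2O[C@@H]1c1ccc(OCc2ccccc2)c(OCc2ccccc2)c1)c1cc(OCc2ccccc2)c(OCc2ccccc2)c(OCc2ccccc2)c1 | intermediate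
21 | procyanidin B-5 3,3'-di-O-gallate | O=C(O[C@@H]1[C@@H](c2c(O)cc3c(c2O)C[C@@H](OC(=O)c2cc(O)c(O)c(O)c2)[C@@H](c2ccc(O)c(O)c2)O3)c2c(O)cc(O)cc2O[C@@H]1c1ccc(O)c(O)c1)c1cc(O)c(O)c(O)c1 | target

Total step count: 12. Longest linear sequence: 10 (steps 1–5, 8–12); the nucleophile branch (steps 6 and 7) leaves the main line at 12 and rejoins it in step 11.

Steps most likely to fail

Step 4. The carbenoid may be consumed by electrophilic attack on the ortho carbon of ring B (five-membered ketone closure), by dimerisation or by traces of water. The tris(enol ether) 10 may also be hydrolysed or polymerise under acid before it aromatises.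
- Fallback: the C4 carbene is generated from an alkyne instead of a diazo group.
- Setting out from 1, ethynylmagnesium bromide (THF, 0 °C) gives (±)-1-[3,4-bis(benzyloxy)phenyl]prop-2-yn-1-ol F1.
- Mitsunobu etherification with 3 (PPh3, DIAD, THF) gives (±)-1,3-bis(benzyloxy)-5-{1-[3,4-bis(benzyloxy)phenyl]prop-2-ynyloxy}benzene F2.
- Gold(I)-catalysed alkyne oxidation (bulky biarylphosphine–AuNTf2, 2,6-dichloropyridine N-oxide, DCE, rt) is a known route from aryl propargyl ethers to chroman-3-ones. It produces the α-oxo carbene at C4, which should add to the same C8a=C4a bond and enter the manifold at 9.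
- The route is rejoined at 11.

Step 5. Enantioface discrimination may be poor because both α-carbons of the ketone are sp3. Racemisation of C2 may be slower than reduction, or enolate formation may stall the catalyst.
- Fallback: C2 is fixed before the ring is made, and C3 is then set by substrate control.
- Setting out from 6, crystallisation with 1-phenylethylamine (the required enantiomer, to be found by trial) gives the 1-phenylethylammonium salt of the (R)-acid F3. Acidification gives (R)-2-[3,4-bis(benzyloxy)phenyl]-2-[3,5-bis(benzyloxy)phenoxy]acetic acid F4.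
- The conditions of step 3 lead through the (R)-mixed anhydride F5 to the (R)-diazoketone F6.
- The conditions of step 4, with short acid contact, lead through the (2R)-norcaradiene F7 and the (2R)-cycloheptafuranone F8 to (2R)-tetra-O-benzylflavan-3-one F9.
- L-Selectride (THF, −78 °C) attacks F9 anti to the 2-aryl group and gives the cis alcohol. The route is rejoined at 12.

Step 11. Attack by the hindered, bromine-deactivated C6 may be slow, so that cation 19 decays by proton loss to the flav-3-ene or by recapture of the liberated alcohol. Acid-induced bromine migration is a further risk.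
- Fallback: a smaller and more reactive nucleophile is used, and the lower gallate is put on afterwards.
- Setting out from 12, NBS (1 equiv, CH2Cl2, −78 °C) gives 8-bromo-5,7,3',4'-tetra-O-benzylepicatechin F10.
- Coupling with 18 under the conditions of step 11 gives the protected dimer with a free 3-OH in the lower unit F11.
- Steglich esterification with 13 rejoins the route at 20.

Further compounds
F1 | step 4 | (±)-1-[3,4-bis(benzyloxy)phenyl]prop-2-yn-1-ol | C#CC(O)c1ccc(OCc2ccccc2)c(OCc2ccccc2)c1
F2 | step 4 | (±)-1,3-bis(benzyloxy)-5-{1-[3,4-bis(benzyloxy)phenyl]prop-2-ynyloxy}benzene | C#CC(Oc1cc(OCc2ccccc2)cc(OCc2ccccc2)c1)c1ccc(OCc2ccccc2)c(OCc2ccccc2)c1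
F3 | step 5 | 1-phenylethylammonium salt of the (R)-acid (the structure does not show the hand of the amine) | [O-]C(=O)[C@H](Oc1cc(OCc2ccccc2)cc(OCc2ccccc2)c1)c1ccc(OCc2ccccc2)c(OCc2ccccc2)c1.CC([NH3+])c1ccccc1
F4 | step 5 | (R)-2-[3,4-bis(benzyloxy)phenyl]-2-[3,5-bis(benzyloxy)phenoxy]acetic acid | OC(=O)[C@H](Oc1cc(OCc2ccccc2)cc(OCc2ccccc2)c1)c1ccc(OCc2ccccc2)c(OCc2ccccc2)c1
F5 | step 5 | (R)-mixed isobutyl carbonic anhydride | CC(C)COC(=O)OC(=O)[C@H](Oc1cc(OCc2ccccc2)cc(OCc2ccccc2)c1)c1ccc(OCc2ccccc2)c(OCc2ccccc2)c1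
F6 | step 5 | (R)-1-diazo-3-[3,4-bis(benzyloxy)phenyl]-3-[3,5-bis(benzyloxy)phenoxy]propan-2-one | [N-]=[N+]=CC(=O)[C@H](Oc1cc(OCc2ccccc2)cc(OCc2ccccc2)c1)c1ccc(OCc2ccccc2)c(OCc2ccccc2)c1
F7 | step 5 | (2R)-norcaradiene | O=C1[C@@H](c2ccc(OCc3ccccc3)c(OCc3ccccc3)c2)OC23C=C(OCc4ccccc4)C=C(OCc4ccccc4)C2C13
F8 | step 5 | (2R)-5,7-bis(benzyloxy)-2-[3,4-bis(benzyloxy)phenyl]-2H-cyclohepta[b]furan-3(3aH)-one | O=C1[C@@H](c2ccc(OCc3ccccc3)c(OCc3ccccc3)c2)OC2=CC(OCc3ccccc3)=CC(OCc3ccccc3)=CC12
F9 | step 5 | (2R)-5,7-bis(benzyloxy)-2-[3,4-bis(benzyloxy)phenyl]chroman-3-one | O=C1Cc2c(OCc3ccccc3)cc(OCc3ccccc3)cc2O[C@@H]1c1ccc(OCc2ccccc2)c(OCc2ccccc2)c1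
F10 | step 11 | 8-bromo-5,7,3',4'-tetra-O-benzylepicatechin | O[C@@H]1Cc2c(OCc3ccccc3)cc(OCc3ccccc3)c(Br)c2O[C@@H]1c1ccc(OCc2ccccc2)c(OCc2ccccc2)c1
F11 | step 11 | protected (4β→6) dimer with free 3-OH in the lower unit | O=C(O[C@@H]1[C@@H](c2c(OCc4ccccc4)c(Br)c3c(c2OCc4ccccc4)C[C@@H](O)[C@@H](c4ccc(OCc5ccccc5)c(OCc5ccccc5)c4)O3)c2c(OCc3ccccc3)c(Br)c(OCc3ccccc3)c(Br)c2O[C@@H]1c1ccc(OCc2ccccc2)c(OCc2ccccc2)c1)c1cc(OCc2ccccc2)c(OCc2ccccc2)c(OCc2ccccc2)c1
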